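**Strategy.** The eleven-membered ring (C1–C11, C1 bearing the vanillate) is opened at C6–C7, a CH2–CH2 bond of the C5–C7 trimethylene bridge that carries no stereochemical information. Unlike the other CH2–CH2 bond, C5–C6, it leaves an allyl group on C4 and not a conjugated diene. Ring-closing metathesis of an acyclic tetraene ester therefore forms the ring and the last skeletal bond in one operation, and the geometry of the transient C6=C7 alkene is erased by diimide. The precursor is the (R)-configured O-silyl vanillate of a trideca-1,4,8,12-tetraen-7-ol that already holds the E (C3=C4) and Z (C10=C11) trisubstituted alkenes, the allyl group on C4 and a vinyl group on quaternary C8.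

Key step: step 11

Remark: ring numbering is C1 (ester carbon), C2, C3=C4 (E, methyl on C4), C5–C7, C8 (gem-dimethyl), C9, C10=C11 (Z, methyl on C11); C1 is (R) in the target, in precursor 17 and in metathesis product 18.

Step 1
Reactants: 1 methyl 3,3-dimethylpent-4-enoate
Product: 2 3,3-dimethylpent-4-enal
Conditions: i-Bu2AlH (1.05 equiv), CH2Cl2, –78 °C; MeOH, then aq KNaC4H4O6 (potassium sodium tartrate); volatile aldehyde taken on as a dried solution
Reagents that add atoms: none
Why: Partial ester reduction, in which the tetrahedral aluminium hemiacetal formed from i-Bu2AlH is stable at –78 °C and releases the aldehyde only on quench, while the isolated vinyl group is inert.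

Step 2
Reactants: 2 3,3-dimethylpent-4-enal
Product: 3 (Z)-6-iodo-3,3-dimethylhepta-1,5-diene
Conditions: EtPPh3I, n-BuLi, THF, 0 → 23 °C; I2, –78 °C; NaN(SiMe3)2, –20 °C; then 2, –78 → –20 °C
Reagents that add atoms: ethyltriphenylphosphonium iodide CC[P+](c1ccccc1)(c1ccccc1)c1ccccc1.[I-]; iodine II
Why: Stork–Zhao-type Wittig olefination, in which the non-stabilised α-iodoethylidene ylide reacts under kinetic control through the oxaphosphetane that places iodine syn to the aldehyde substituent, so loss of Ph3PO should give the Z-iodoalkene needed for the Z C10=C11 bond.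

Step 3
Reactants: 4 pent-3-yn-1-ol
Product: 6 (E)-4-iodopent-3-en-1-ol, via alkenylzirconocene 5 (not isolated)
Conditions: Cp2Zr(H)Cl (2.5 equiv), THF, 23 °C; I2, 0 °C; H2O
Reagents that add atoms: iodine II
Why: Hydrozirconation–iodinolysis, in which syn addition of Zr–H, equilibrated by excess hydride so that zirconium settles on the less hindered methyl-bearing alkyne carbon, followed by C–Zr cleavage by iodine with retention, fixes the E geometry later found at C3=C4.

Step 4
Reactants: 6 (E)-4-iodopent-3-en-1-ol; 7 allyltributylstannane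
Product: 8 (E)-4-methylhepta-3,6-dien-1-ol
Conditions: PdCl2(MeCN)2 (5 mol %), DMF, 23 °C
Reagents that add atoms: none
Why: Stille coupling, in which oxidative addition of the alkenyl iodide to zerovalent palladium formed in situ, allyl transfer from tin and reductive elimination replace iodine by allyl with retention of alkene geometry, and the free hydroxyl is tolerated.

Step 5
Reactants: 8 (E)-4-methylhepta-3,6-dien-1-ol
Product: 9 (E)-4-methylhepta-3,6-dienal
Conditions: Dess–Martin periodinane, NaHCO3, CH2Cl2, 0 °C; used at once without chromatography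
Reagents that add atoms: none
Why: Dess–Martin oxidation, in which ligand exchange at iodine and intramolecular proton abstraction oxidise the primary alcohol under bicarbonate-buffered, non-enolising conditions, so the skipped diene should not move into conjugation.

Step 6
Reactants: 3 (Z)-6-iodo-3,3-dimethylhepta-1,5-diene; 9 (E)-4-methylhepta-3,6-dienal
Product: 11 rac-(4E,8Z)-4,8,11,11-tetramethyltrideca-1,4,8,12-tetraen-7-ol, via alkenyllithium 10 (not isolated)
Conditions: 3 (1.2 equiv), t-BuLi (2.4 equiv), Et2O, –78 °C; then 9, –78 °C; H2O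
Reagents that add atoms: none
Why: Lithium–iodine exchange followed by 1,2-addition, in which exchange with two equivalents of t-BuLi retains the alkene geometry and fast carbonyl addition at –78 °C forms the C1–C11 bond without control at C1, which steps 7 and 8 then set.

Step 7
Reactants: 11 rac-(4E,8Z)-4,8,11,11-tetramethyltrideca-1,4,8,12-tetraen-7-ol
Product: 12 (4E,8Z)-4,8,11,11-tetramethyltrideca-1,4,8,12-tetraen-7-one
Conditions: Dess–Martin periodinane, NaHCO3, CH2Cl2, 0 °C
Reagents that add atoms: none
Why: Dess–Martin oxidation of the secondary allylic alcohol under bicarbonate buffer should give the enone without a base strong enough to conjugate the C3=C4 bond or isomerise the Z-enone.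

Step 8
Reactants: 12 (4E,8Z)-4,8,11,11-tetramethyltrideca-1,4,8,12-tetraen-7-one
Product: 13 (4E,7R,8Z)-4,8,11,11-tetramethyltrideca-1,4,8,12-tetraen-7-ol
Conditions: (S)-2-methyl-CBS-oxazaborolidine (0.2 equiv), catecholborane (1.5 equiv), toluene, –78 °C; MeOH, then aq NaOH wash
Reagents that add atoms: none
Why: Corey–Bakshi–Shibata reduction, in which the ketone binds the oxazaborolidine boron anti to its larger α-branched Z-alkenyl substituent and takes hydride from the nitrogen-bound catecholborane on one face only, which with the (S)-catalyst should give the (R)-carbinol at C1, and catecholborane at –78 °C does not hydroborate the terminal alkenes.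

Step 9
Reactants: 14 vanillic acid
Product: 16 4-[(tert-butyldimethylsilyl)oxy]-3-methoxybenzoic acid, via silyl ester 15 (not isolated)
Conditions: TBSCl (2.5 equiv), imidazole, DMF, 23 °C; then AcOH/THF/H2O, 23 °C
Reagents that add atoms: tert-butyldimethylsilyl chloride CC(C)(C)[Si](C)(C)Cl
Why: Silyl protection, in which TBSCl/imidazole silylates both the phenol and the carboxylic acid and the far more labile silyl ester is then hydrolysed selectively by mild aqueous acid, leaving the aryl silyl ether.

Step 10
Reactants: 13 (4E,7R,8Z)-4,8,11,11-tetramethyltrideca-1,4,8,12-tetraen-7-ol; 16 4-[(tert-butyldimethylsilyl)oxy]-3-methoxybenzoic acid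
Product: 17 (4E,7R,8Z)-4,8,11,11-tetramethyltrideca-1,4,8,12-tetraen-7-yl 4-[(tert-butyldimethylsilyl)oxy]-3-methoxybenzoate
Conditions: DCC, DMAP (0.2 equiv), CH2Cl2, 0 → 23 °C
Reagents that add atoms: none
Why: Steglich esterification, in which DMAP-catalysed acyl transfer from the O-acylisourea acylates the hindered secondary allylic hydroxyl without breaking the C1–O bond, so the (R) configuration is retained.

Step 11
Reactants: 17 (4E,7R,8Z)-4,8,11,11-tetramethyltrideca-1,4,8,12-tetraen-7-yl 4-[(tert-butyldimethylsilyl)oxy]-3-methoxybenzoate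
Product: 18 (1R,2Z,6E,9E)-2,5,5,9-tetramethylcycloundeca-2,6,9-trien-1-yl 4-[(tert-butyldimethylsilyl)oxy]-3-methoxybenzoate (6E drawn; the 6Z isomer would serve equally)
Conditions: second-generation Hoveyda–Grubbs catalyst RuCl2(H2IMes)(=CH-C6H4-2-O-i-Pr) (10 mol %, two portions), 1,4-benzoquinone (20 mol %), toluene (1 mM), 80 °C, argon sparge
Reagents that add atoms: none
Why: Ring-closing olefin metathesis, in which the ruthenium alkylidene exchanges onto the unhindered allyl terminus (C6), adds to the vinyl group on C8 through a ruthenacyclobutane and cycloreverts, forming C6=C7 and releasing ethylene, whose removal drives the reaction. The closest known reaction type is ring-closing metathesis of 1,ω-dienes to medium-ring and humulene-type carbocycles. The eleven-membered ring is closed end to end, terminal alkene onto terminal alkene, with C6 and C7 both becoming ring atoms. No stereocentre is formed, C1 is a spectator, and the geometry of the new alkene does not matter because step 12 removes it. The selectivity needed is site selectivity among four alkenes: the two trisubstituted alkenes are too hindered to react, and the E geometry of C3=C4 forbids closure of the C6 alkylidene onto C10=C11, which would put a trans double bond into a seven- or eight-membered ring. High dilution counters oligomerisation, which is slow anyway at the neopentyl vinyl group, and benzoquinone suppresses hydride-mediated migration of the terminal allyl double bond.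

Step 12
Reactants: 18 (1R,2Z,6E,9E)-2,5,5,9-tetramethylcycloundeca-2,6,9-trien-1-yl 4-[(tert-butyldimethylsilyl)oxy]-3-methoxybenzoate
Product: 19 (1R,2Z,9E)-2,5,5,9-tetramethylcycloundeca-2,9-dien-1-yl 4-[(tert-butyldimethylsilyl)oxy]-3-methoxybenzoate
Conditions: 2-nitrobenzenesulfonylhydrazide (portionwise), Et3N, CH2Cl2, 23 °C
Reagents that add atoms: none
Why: Diimide reduction, in which concerted syn transfer of two hydrogens from HN=NH is strongly slowed by alkene substitution, so the disubstituted C6=C7 bond should be saturated whichever its geometry while the two trisubstituted alkenes, the ester, the arene and the silyl ether stay untouched.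

Step 13
Reactants: 19 (1R,2Z,9E)-2,5,5,9-tetramethylcycloundeca-2,9-dien-1-yl 4-[(tert-butyldimethylsilyl)oxy]-3-methoxybenzoate
Product: 20 (1R,2Z,9E)-2,5,5,9-tetramethylcycloundeca-2,9-dien-1-yl 4-hydroxy-3-methoxybenzoate (CNP0246909.1)
Conditions: Bu4NF, AcOH (1:1), THF, 0 °C
Reagents that add atoms: none
Why: Fluoride-mediated desilylation, in which fluoride attacks silicon of the aryl silyl ether and acetic acid protonates the phenoxide at once, so the allylic ester and the C1 stereocentre are not disturbed.

**Compound list**

1 | methyl 3,3-dimethylpent-4-enoate | COC(=O)CC(C)(C)C=C | starting material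
2 | 3,3-dimethylpent-4-enal | O=CCC(C)(C)C=C | intermediate
3 | (Z)-6-iodo-3,3-dimethylhepta-1,5-diene | C/C(I)=C/CC(C)(C)C=C | intermediate
4 | pent-3-yn-1-ol | CC#CCCO | starting material
5 | alkenylzirconocene: Cp2Zr(Cl) on C4 of the pent-3-en-1-olate, syn to H on C3, and Cp2Zr(Cl) on oxygen | C/C(=C\CCO[Zr](Cl)(C1C=CC=C1)C1C=CC=C1)[Zr](Cl)(C1C=CC=C1)C1C=CC=C1 | intermediate
6 | (E)-4-iodopent-3-en-1-ol | C/C(I)=C\CCO | intermediate
7 | allyltributylstannane | C=CC[Sn](CCCC)(CCCC)CCCC | starting material
8 | (E)-4-methylhepta-3,6-dien-1-ol | C=CC/C(C)=C/CCO | intermediate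
9 | (E)-4-methylhepta-3,6-dienal | C=CC/C(C)=C/CC=O | intermediate
10 | [(2E)-5,5-dimethylhepta-2,6-dien-2-yl]lithium (lithium cis to C4H2, geometry of 3 retained) | C/C([Li])=C/CC(C)(C)C=C | intermediate
11 | rac-(4E,8Z)-4,8,11,11-tetramethyltrideca-1,4,8,12-tetraen-7-ol | C=CC/C(C)=C/CC(O)/C(C)=C\CC(C)(C)C=C | intermediate
12 | (4E,8Z)-4,8,11,11-tetramethyltrideca-1,4,8,12-tetraen-7-one | C=CC/C(C)=C/CC(=O)/C(C)=C\CC(C)(C)C=C | intermediate
13 | (4E,7R,8Z)-4,8,11,11-tetramethyltrideca-1,4,8,12-tetraen-7-ol | O[C@H](C/C=C(\C)CC=C)/C(C)=C\CC(C)(C)C=C | intermediate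
14 | vanillic acid (4-hydroxy-3-methoxybenzoic acid) | COc1cc(C(=O)O)ccc1O | starting material
15 | tert-butyldimethylsilyl 4-[(tert-butyldimethylsilyl)oxy]-3-methoxybenzoate | COc1cc(C(=O)O[Si](C)(C)C(C)(C)C)ccc1O[Si](C)(C)C(C)(C)C | intermediate
16 | 4-[(tert-butyldimethylsilyl)oxy]-3-methoxybenzoic acid | COc1cc(C(=O)O)ccc1O[Si](C)(C)C(C)(C)C | intermediate
17 | (4E,7R,8Z)-4,8,11,11-tetramethyltrideca-1,4,8,12-tetraen-7-yl 4-[(tert-butyldimethylsilyl)oxy]-3-methoxybenzoate | COc1cc(C(=O)O[C@H](C/C=C(\C)CC=C)/C(C)=C\CC(C)(C)C=C)ccc1O[Si](C)(C)C(C)(C)C | intermediate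
18 | (1R,2Z,6E,9E)-2,5,5,9-tetramethylcycloundeca-2,6,9-trien-1-yl 4-[(tert-butyldimethylsilyl)oxy]-3-methoxybenzoate | COc1cc(C(=O)O[C@@H]2C/C=C(\C)C/C=C/C(C)(C)C/C=C\2C)ccc1O[Si](C)(C)C(C)(C)C | intermediate
19 | (1R,2Z,9E)-2,5,5,9-tetramethylcycloundeca-2,9-dien-1-yl 4-[(tert-butyldimethylsilyl)oxy]-3-methoxybenzoate | COc1cc(C(=O)O[C@@H]2C/C=C(\C)CCCC(C)(C)C/C=C\2C)ccc1O[Si](C)(C)C(C)(C)C | intermediate
20 | (1R,2Z,9E)-2,5,5,9-tetramethylcycloundeca-2,9-dien-1-yl 4-hydroxy-3-methoxybenzoate | COc1cc(C(=O)O[C@@H]2C/C=C(\C)CCCC(C)(C)C/C=C\2C)ccc1O | target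

**Total step count:** 13

**Longest linear sequence:** 10 steps (4 → 6 → 8 → 9 → 11 → 12 → 13 → 17 → 18 → 19 → 20; steps 3, 4, 5, 6, 7, 8, 10, 11, 12, 13)

**Steps most likely to fail**

Step 11. Intermolecular metathesis (oligomerisation) may outrun closure of the strained eleven-membered ring, or hydride species formed from the catalyst may shift the terminal allyl double bond before closure. The fallback uses metathesis only between two molecules and closes the ring at C1–C11 by a chromium-mediated carbonyl addition. It sets out from iodide 3 (in excess) and dienol 8. Cross-metathesis with the same catalyst in CH2Cl2 at 40 °C should give (3E,6E,10Z)-11-iodo-4,8,8-trimethyldodeca-3,6,10-trien-1-ol F1, whose C6=C7 geometry is again irrelevant. Diimide from 2-nitrobenzenesulfonylhydrazide/Et3N should saturate only that disubstituted alkene to give (3E,10Z)-11-iodo-4,8,8-trimethyldodeca-3,10-dien-1-ol F2. Buffered Dess–Martin oxidation should give (3E,10Z)-11-iodo-4,8,8-trimethyldodeca-3,10-dienal F3. An intramolecular Nozaki–Hiyama–Kishi reaction (CrCl2 in excess, NiCl2 catalytic, DMSO, high dilution) should close the ring to racemic (2Z,9E)-2,5,5,9-tetramethylcycloundeca-2,9-dien-1-ol F4. Dess–Martin oxidation should then give (2Z,9E)-2,5,5,9-tetramethylcycloundeca-2,9-dien-1-one F5, and the oxazaborolidine/catecholborane reduction of step 8 should give (1R,2Z,9E)-2,5,5,9-tetramethylcycloundeca-2,9-dien-1-ol F6. DCC/DMAP esterification with acid 16 comes back to the route at 19.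

Step 6. Proton transfer from the doubly activated C2 methylene of the aldehyde to the strongly basic alkenyllithium (enolisation) may compete with addition, and the C3=C4 double bond may drift into conjugation while the aldehyde is handled. The fallback changes the carbonyl partner to a bench-stable N-methoxy-N-methylamide, so that the same alkenyllithium delivers the ketone directly. It sets out from dienol 8. Oxidation with TEMPO (catalytic)/PhI(OAc)2 in MeCN–H2O should give (E)-4-methylhepta-3,6-dienoic acid F7. Coupling with MeNH(OMe)·HCl (EDC·HCl, N-methylmorpholine, CH2Cl2) should give (E)-N-methoxy-N,4-dimethylhepta-3,6-dienamide F8. Addition of alkenyllithium 10 (from 3, t-BuLi, Et2O, –78 °C) and collapse of the chelated tetrahedral intermediate on work-up should give ketone 12, where the route is rejoined; aldehyde 9, alcohol 11 and step 7 are bypassed.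

Step 8. Facial discrimination between the twisted Z-alkenyl group and the allylic methylene may be insufficient, or the C3=C4 double bond may migrate into conjugation in the skipped dienone before reduction. The fallback replaces the asymmetric reduction by a classical resolution that never passes through the ketone. It sets out from racemic alcohol 11. Esterification with (S)-2-methoxy-2-phenylacetic acid (DCC, DMAP, CH2Cl2) should give two diastereomers, (4E,7R,8Z)-4,8,11,11-tetramethyltrideca-1,4,8,12-tetraen-7-yl (S)-2-methoxy-2-phenylacetate F9 and (4E,7S,8Z)-4,8,11,11-tetramethyltrideca-1,4,8,12-tetraen-7-yl (S)-2-methoxy-2-phenylacetate F10. These are to be separated by chromatography and assigned from the phenyl shielding pattern in their proton NMR spectra. Hydrolysis of F9 (LiOH, THF/MeOH/H2O, 0 °C) comes back to the route at 13; F10 is set aside.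

**Further compounds**

F1 | step 11 | (3E,6E,10Z)-11-iodo-4,8,8-trimethyldodeca-3,6,10-trien-1-ol | OCC/C=C(\C)C/C=C/C(C)(C)C/C=C(/C)I
F2 | step 11 | (3E,10Z)-11-iodo-4,8,8-trimethyldodeca-3,10-dien-1-ol | OCC/C=C(\C)CCCC(C)(C)C/C=C(/C)I
F3 | step 11 | (3E,10Z)-11-iodo-4,8,8-trimethyldodeca-3,10-dienal | O=CC/C=C(\C)CCCC(C)(C)C/C=C(/C)I
F4 | step 11 | rac-(2Z,9E)-2,5,5,9-tetramethylcycloundeca-2,9-dien-1-ol | OC1C/C=C(\C)CCCC(C)(C)C/C=C\1C
F5 | step 11 | (2Z,9E)-2,5,5,9-tetramethylcycloundeca-2,9-dien-1-one | O=C1C/C=C(\C)CCCC(C)(C)C/C=C\1C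
F6 | step 11 | (1R,2Z,9E)-2,5,5,9-tetramethylcycloundeca-2,9-dien-1-ol | O[C@@H]1C/C=C(\C)CCCC(C)(C)C/C=C\1C
F7 | step 6 | (E)-4-methylhepta-3,6-dienoic acid | C=CC/C(C)=C/CC(=O)O
F8 | step 6 | (E)-N-methoxy-N,4-dimethylhepta-3,6-dienamide | C=CC/C(C)=C/CC(=O)N(C)OC
F9 | step 8 | (4E,7R,8Z)-4,8,11,11-tetramethyltrideca-1,4,8,12-tetraen-7-yl (S)-2-methoxy-2-phenylacetate | CO[C@H](C(=O)O[C@H](C/C=C(\C)CC=C)/C(C)=C\CC(C)(C)C=C)c1ccccc1
F10 | step 8 | (4E,7S,8Z)-4,8,11,11-tetramethyltrideca-1,4,8,12-tetraen-7-yl (S)-2-methoxy-2-phenylacetate | CO[C@H](C(=O)O[C@@H](C/C=C(\C)CC=C)/C(C)=C\CC(C)(C)C=C)c1ccccc1
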